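**Retrosynthetic overview**
1. Enabling feature: ring B, the 3(2H)-furanone O–C3=C2–C1(=O)–C10, is the cyclised form of an α′-hydroxy-ynone, and its C1–C2 bond is also a bond of the ten-membered carbocycle (ring A, C1–C10). Cutting C1–C2 and O–C3 therefore opens rings A and B together and leaves monocyclic lactone 25, which carries a C10 hydroxy thiol ester and a terminal (Z)-enyne.
2. 25 comes from 22 by inversion/methacrylation at C8 and C–Si cleavage; 22 comes from a C7–C8 Barbier union of bromomethyl-butenolide 14 with aldehyde 20.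
3. 14 comes from enal 6 (asymmetric alkynylation sets C6; hydroalumination/iodination; carbonylative lactonization), and 6 from mono-silylated butynediol 1. 20 comes from diol ester 15, which brings C9 and C10.
4. Ring order: butenolide, then α-methylene-γ-lactone (ring C), then rings A and B together in the key step; O-desilylation last.

Key step: step 15

Remark: locants C1–C15 are germacrane locants of the target (C1 ketone, C2=C3 furanone alkene, C4=C5, C6 lactone carbinol, C8 methacrylate, C9 senecioate, C10 quaternary, C11=C13 methylene, C12 lactone carbonyl, C15 hydroxymethyl).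
Assumption: diol ester 15 is bought (a bulk nucleoside-drug intermediate); otherwise it is two steps from (R)-glyceraldehyde acetonide (Wittig olefination, dihydroxylation).
Assumption: the ProPhenol antipode is the one that delivers the alkynylzinc to the Si face of enal 6; (S,S)-ProPhenol is written, and its mirror image is used if the facial sense is the opposite.

**Route**

Step 1
Reactants: 1 4-[(tert-butyldimethylsilyl)oxy]but-2-yn-1-ol
Product: 3 (Z)-4-[(tert-butyldimethylsilyl)oxy]-3-iodobut-2-en-1-ol, via cyclic alkenylalanate 2 (not isolated)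
Conditions: NaAlH2(OCH2CH2OMe)2 (Red-Al), THF, 0 °C; then I2, THF, −78 °C
Reagents that add atoms: iodine, [I][I]
Why: Hydroxyl-directed trans-hydroalumination of the propargylic alcohol puts aluminium on the distal alkyne carbon in a five-membered alkoxyaluminate, and iodinolysis with retention gives the (Z)-3-iodoallylic alcohol, which fixes the later C4=C5 geometry (iodine cis to the CH2OH that becomes C6).

Step 2
Reactants: 3 (Z)-4-[(tert-butyldimethylsilyl)oxy]-3-iodobut-2-en-1-ol; 4 ethynyltrimethylsilane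
Product: 5 (E)-3-{[(tert-butyldimethylsilyl)oxy]methyl}-5-(trimethylsilyl)pent-2-en-4-yn-1-ol (alkyne cis to CH2OH)
Conditions: PdCl2(PPh3)2 (3 mol%), CuI (6 mol%), Et3N, THF, rt
Reagents that add atoms: ethynyltrimethylsilane (4), C#C[Si](C)(C)C
Why: Sonogashira coupling of a vinyl iodide proceeds with retention of alkene geometry, so the C2≡C3 alkyne ends cis to the future C6.

Step 3
Reactants: 5 (E)-3-{[(tert-butyldimethylsilyl)oxy]methyl}-5-(trimethylsilyl)pent-2-en-4-yn-1-ol
Product: 6 (E)-3-{[(tert-butyldimethylsilyl)oxy]methyl}-5-(trimethylsilyl)pent-2-en-4-ynal (alkyne cis to CHO)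
Conditions: MnO2, CH2Cl2, rt
Reagents that add atoms: none
Why: MnO2 oxidation of the allylic alcohol is neutral, so the cis aldehyde/alkyne arrangement should not isomerize and the silyl groups should survive.

Step 4
Reactants: 6 (E)-3-{[(tert-butyldimethylsilyl)oxy]methyl}-5-(trimethylsilyl)pent-2-en-4-ynal; 7 triethyl(prop-2-yn-1-yloxy)silane
Product: 9 (4R,5E)-6-{[(tert-butyldimethylsilyl)oxy]methyl}-1-[(triethylsilyl)oxy]-8-(trimethylsilyl)oct-5-ene-2,7-diyn-4-ol, via alkynyl(methyl)zinc 8 (not isolated)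
Conditions: (S,S)-ProPhenol (20 mol%), Me2Zn (3 equiv), Ph3P=O (40 mol%), toluene, 0–4 °C
Reagents that add atoms: triethyl(prop-2-yn-1-yloxy)silane (7), C#CCO[Si](CC)(CC)CC
Why: Dinuclear zinc–ProPhenol asymmetric alkynylation of an α,β-unsaturated aldehyde, in which the chiral dizinc pocket delivers the alkynylzinc to the Si face of the aldehyde and so sets C6 (4R in 9).

Step 5
Reactants: 9 (4R,5E)-6-{[(tert-butyldimethylsilyl)oxy]methyl}-1-[(triethylsilyl)oxy]-8-(trimethylsilyl)oct-5-ene-2,7-diyn-4-ol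
Product: 11 (2Z,4R,5E)-6-{[(tert-butyldimethylsilyl)oxy]methyl}-2-iodo-1-[(triethylsilyl)oxy]-8-(trimethylsilyl)octa-2,5-dien-7-yn-4-ol, via cyclic alkenylalanate 10 (not isolated)
Conditions: NaAlH2(OCH2CH2OMe)2 (Red-Al), THF, −20 to 0 °C; then I2, THF, −78 °C
Reagents that add atoms: iodine, [I][I]
Why: A second hydroxyl-directed trans-hydroalumination/iodination, now across C7≡C11, puts iodine on C11 cis to the C6 carbinol (the geometry needed for lactonization), and the low temperature should suppress β-elimination of the silyloxy group to an allene.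

Step 6
Reactants: 11 (2Z,4R,5E)-6-{[(tert-butyldimethylsilyl)oxy]methyl}-2-iodo-1-[(triethylsilyl)oxy]-8-(trimethylsilyl)octa-2,5-dien-7-yn-4-ol
Product: 12 (5R)-5-[(1E)-2-{[(tert-butyldimethylsilyl)oxy]methyl}-4-(trimethylsilyl)but-1-en-3-yn-1-yl]-3-{[(triethylsilyl)oxy]methyl}furan-2(5H)-one
Conditions: PdCl2(PPh3)2 (5 mol%), CO (1 atm), K2CO3, THF, rt
Reagents that add atoms: carbon monoxide, [C-]#[O+]
Why: Palladium-catalysed carbonylative lactonization of a (Z)-3-iodoallylic alcohol (oxidative addition, CO insertion, capture of the acylpalladium by the C6 hydroxyl) gives the butenolide with C12 in place and does not touch the C6 stereocentre.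

Step 7
Reactants: 12 (5R)-5-[(1E)-2-{[(tert-butyldimethylsilyl)oxy]methyl}-4-(trimethylsilyl)but-1-en-3-yn-1-yl]-3-{[(triethylsilyl)oxy]methyl}furan-2(5H)-one
Product: 13 (5R)-5-[(1E)-2-{[(tert-butyldimethylsilyl)oxy]methyl}-4-(trimethylsilyl)but-1-en-3-yn-1-yl]-3-(hydroxymethyl)furan-2(5H)-one
Conditions: PPTS (cat.), MeOH, 0 °C
Reagents that add atoms: none
Why: Acidic methanolysis removes the triethylsilyl ether much faster than the primary tert-butyldimethylsilyl ether, and the non-basic medium protects the acidic γ-hydrogen at C6.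

Step 8
Reactants: 13 (5R)-5-[(1E)-2-{[(tert-butyldimethylsilyl)oxy]methyl}-4-(trimethylsilyl)but-1-en-3-yn-1-yl]-3-(hydroxymethyl)furan-2(5H)-one
Product: 14 (5R)-3-(bromomethyl)-5-[(1E)-2-{[(tert-butyldimethylsilyl)oxy]methyl}-4-(trimethylsilyl)but-1-en-3-yn-1-yl]furan-2(5H)-one
Conditions: CBr4, PPh3, CH2Cl2, 0 °C
Reagents that add atoms: carbon tetrabromide, BrC(Br)(Br)Br
Why: Appel bromination of the primary allylic alcohol is neutral and should give the 2-(alkoxycarbonyl)allyl bromide without touching the silyl groups or the C6 stereocentre.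

Step 9
Reactants: 15 ethyl (2S,3R)-3-[(4R)-2,2-dimethyl-1,3-dioxolan-4-yl]-2,3-dihydroxy-2-methylpropanoate
Product: 16 S-ethyl (2S,3R)-3-[(4R)-2,2-dimethyl-1,3-dioxolan-4-yl]-2,3-dihydroxy-2-methylpropanethioate
Conditions: Me3Al, EtSH, CH2Cl2, 0 °C to rt
Reagents that add atoms: ethanethiol, CCS
Why: Dimethylaluminium ethanethiolate, made in the flask, converts the chelating α-hydroxy ester into the thiol ester (aluminium-thiolate ester-to-thioester exchange) without affecting the C9 and C10 stereocentres or the acetonide.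

Step 10
Reactants: 16 S-ethyl (2S,3R)-3-[(4R)-2,2-dimethyl-1,3-dioxolan-4-yl]-2,3-dihydroxy-2-methylpropanethioate; 17 3-methylbut-2-enoyl chloride
Product: 18 S-ethyl (2S,3R)-3-[(4R)-2,2-dimethyl-1,3-dioxolan-4-yl]-2-hydroxy-2-methyl-3-[(3-methylbut-2-enoyl)oxy]propanethioate
Conditions: pyridine, DMAP (cat.), CH2Cl2, 0 °C
Reagents that add atoms: 3-methylbut-2-enoyl chloride (17), CC(C)=CC(=O)Cl
Why: Acylation with the acid chloride is selective for the secondary C9 hydroxyl over the hindered tertiary C10 hydroxyl, and the weak base avoids deconjugation of the senecioyl group through its vinylketene.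

Step 11
Reactants: 18 S-ethyl (2S,3R)-3-[(4R)-2,2-dimethyl-1,3-dioxolan-4-yl]-2-hydroxy-2-methyl-3-[(3-methylbut-2-enoyl)oxy]propanethioate
Product: 20 S-ethyl (2S,3S)-2-hydroxy-2-methyl-3-[(3-methylbut-2-enoyl)oxy]-4-oxobutanethioate, via deprotected diol 19 (not isolated)
Conditions: H5IO6, EtOAc, rt
Reagents that add atoms: none
Why: Periodic acid hydrolyses the terminal acetonide and cleaves the freed 1,2-diol in one pot (glycol cleavage) to give the C8 aldehyde under non-basic conditions that should not epimerize C9, and the acylated C9 oxygen leaves no other vicinal diol.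

Step 12
Reactants: 14 (5R)-3-(bromomethyl)-5-[(1E)-2-{[(tert-butyldimethylsilyl)oxy]methyl}-4-(trimethylsilyl)but-1-en-3-yn-1-yl]furan-2(5H)-one; 20 S-ethyl (2S,3S)-2-hydroxy-2-methyl-3-[(3-methylbut-2-enoyl)oxy]-4-oxobutanethioate
Product: 22 α-methylene-γ-butyrolactone carbinol (6R,7R,8R,9R,10S; 6,7-trans lactone; free 8-OH; 9-O-senecioate; free 10-OH; C1 S-ethyl thiol ester), via allylzinc bromide 21 (not isolated)
Conditions: Zn dust, THF/sat. aq. NH4Cl, 0 °C to rt; crude product used directly
Reagents that add atoms: none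
Why: Zinc-mediated Barbier allylation with a 3-(bromomethyl)butenolide reacts at the ring γ-carbon (C7) through a closed six-membered transition state, so C7–C8 forms anti to the C6 substituent (trans-lactone), the ring-locked (E)-type allylzinc gives the 7,8-anti adduct, and Felkin–Anh attack anti to the C9 acyloxy group points to the same 8R carbinol, the three controls reinforcing one another.

Step 13
Reactants: 22 α-methylene-γ-butyrolactone carbinol (8R); 23 methacrylic acid
Product: 24 8-O-methacrylate (6R,7S,8S,9R,10S) with C-silylated enyne, 15-O-TBS ether, free 10-OH and C1 S-ethyl thiol ester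
Conditions: PPh3, DIAD, toluene, −20 °C to rt
Reagents that add atoms: methacrylic acid (23), C=C(C)C(=O)O
Why: Mitsunobu esterification displaces the activated C8 oxygen by SN2 attack of methacrylate, which inverts C8 to the required 8S configuration and installs the methacrylate at the same time, while the tertiary C10 hydroxyl does not react.

Step 14
Reactants: 24 8-O-methacrylate with C-silylated enyne
Product: 25 cyclization precursor: same lactone with terminal alkyne C2≡C3, free 10-OH and C1 S-ethyl thiol ester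
Conditions: Bu4NF, AcOH, THF, −20 °C
Reagents that add atoms: none
Why: Buffered fluoride cleaves the C(sp)–SiMe3 bond far faster than the primary silyl ether, and the acetic acid buffer shields the thiol ester, the esters and the Michael acceptors from basic fluoride.

Step 15
Reactants: 25 cyclization precursor (terminal alkyne, C10 hydroxy thiol ester)
Product: 27 15-O-tert-butyldimethylsilyl ether of the target, via macrocyclic hydroxy-ynone 26 (not isolated)
Conditions: PdCl2(dppf) (20 mol%), P(2-furyl)3 (50 mol%), CuI (2 equiv), Et3N, DMF, 50 °C, argon, syringe-pump addition of 25 to a final 1 mM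
Reagents that add atoms: none
Why: Proposed new method: zerovalent palladium inserts into the C1(acyl)–S bond, CuI takes up the thiolate and supplies the copper acetylide of C2≡C3, and C(acyl)–C(sp) reductive elimination closes ring A as hydroxy-ynone 26, whose C10 hydroxyl then adds to C3 under Et3N/CuI to give the furanone; the closest known reactions are the intermolecular Pd/Cu coupling of thiol esters with 1-alkynes to ynones and the base- or metal-promoted cyclization of α′-hydroxy-ynones to 3(2H)-furanones, here merged and run as a macrocyclization. Ring A closes by reductive elimination from an eleven-membered acyl(alkynyl)palladium chelate, and ring B closes by 5-endo-dig oxa-Michael addition, which also turns the strained ten-membered enynone into the unstrained 11-oxabicyclo[6.2.1]undecadienone. No stereocentre is created: C10 keeps its configuration because its C–O bond is never broken and it has no α-hydrogen, and the C4=C5 geometry is untouched. The step needs cyclization over oligomerization, which slow addition at high dilution and the preorganization by the (Z)-C4=C5 bond and the trans-lactone should secure. It needs chemoselectivity for the thiol ester over the four O-esters, which the much easier C–S insertion and the thiophilicity of copper should secure. O-addition at C3 is the only geometrically possible Michael mode, since the 4-exo alternative is excluded.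

Step 16
Reactants: 27 15-O-tert-butyldimethylsilyl ether of the target
Product: 28 target, (4Z,6R,7S,8S,9R,10S)-15-hydroxy-8-(methacryloyloxy)-9-[(3-methylbut-2-enoyl)oxy]-1-oxo-3,10-epoxygermacra-2,4,11(13)-trien-12,6-olide
Conditions: HF·pyridine, pyridine, THF, 0 °C to rt
Reagents that add atoms: none
Why: HF·pyridine removes the primary silyl ether under mildly acidic conditions that the furanone, the α-methylene lactone and both esters should tolerate, and no stereocentre is affected.

**Compound list**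
1 | 4-[(tert-butyldimethylsilyl)oxy]but-2-yn-1-ol | OCC#CCO[Si](C)(C)C(C)(C)C | starting material
2 | cyclic sodium alkenylalanate from 1 (Al on C3, ring through O1) | [Na+].COCCO[Al-]1(OCCOC)OCC=C1CO[Si](C)(C)C(C)(C)C | intermediate
3 | (Z)-4-[(tert-butyldimethylsilyl)oxy]-3-iodobut-2-en-1-ol | OC/C=C(\I)CO[Si](C)(C)C(C)(C)C | intermediate
4 | ethynyltrimethylsilane | C#C[Si](C)(C)C | starting material
5 | (E)-3-{[(tert-butyldimethylsilyl)oxy]methyl}-5-(trimethylsilyl)pent-2-en-4-yn-1-ol | OC/C=C(\C#C[Si](C)(C)C)CO[Si](C)(C)C(C)(C)C | intermediate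
6 | (E)-3-{[(tert-butyldimethylsilyl)oxy]methyl}-5-(trimethylsilyl)pent-2-en-4-ynal | O=C/C=C(\C#C[Si](C)(C)C)CO[Si](C)(C)C(C)(C)C | intermediate
7 | triethyl(prop-2-yn-1-yloxy)silane | C#CCO[Si](CC)(CC)CC | starting material
8 | methyl[3-(triethylsilyloxy)prop-1-yn-1-yl]zinc | C[Zn]C#CCO[Si](CC)(CC)CC | intermediate
9 | (4R,5E)-6-{[(tert-butyldimethylsilyl)oxy]methyl}-1-[(triethylsilyl)oxy]-8-(trimethylsilyl)oct-5-ene-2,7-diyn-4-ol | O[C@H](/C=C(/CO[Si](C)(C)C(C)(C)C)C#C[Si](C)(C)C)C#CCO[Si](CC)(CC)CC | intermediate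
10 | cyclic sodium alkenylalanate from 9 (Al on C11, ring through the C6 oxygen) | [Na+].COCCO[Al-]1(OCCOC)O[C@H](/C=C(/CO[Si](C)(C)C(C)(C)C)C#C[Si](C)(C)C)C=C1CO[Si](CC)(CC)CC | intermediate
11 | (2Z,4R,5E)-6-{[(tert-butyldimethylsilyl)oxy]methyl}-2-iodo-1-[(triethylsilyl)oxy]-8-(trimethylsilyl)octa-2,5-dien-7-yn-4-ol | O[C@H](/C=C(/CO[Si](C)(C)C(C)(C)C)C#C[Si](C)(C)C)/C=C(\I)CO[Si](CC)(CC)CC | intermediate
12 | (5R)-5-[(1E)-2-{[(tert-butyldimethylsilyl)oxy]methyl}-4-(trimethylsilyl)but-1-en-3-yn-1-yl]-3-{[(triethylsilyl)oxy]methyl}furan-2(5H)-one | CC[Si](CC)(CC)OCC1=C[C@@H](/C=C(/CO[Si](C)(C)C(C)(C)C)C#C[Si](C)(C)C)OC1=O | intermediate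
13 | (5R)-5-[(1E)-2-{[(tert-butyldimethylsilyl)oxy]methyl}-4-(trimethylsilyl)but-1-en-3-yn-1-yl]-3-(hydroxymethyl)furan-2(5H)-one | OCC1=C[C@@H](/C=C(/CO[Si](C)(C)C(C)(C)C)C#C[Si](C)(C)C)OC1=O | intermediate
14 | (5R)-3-(bromomethyl)-5-[(1E)-2-{[(tert-butyldimethylsilyl)oxy]methyl}-4-(trimethylsilyl)but-1-en-3-yn-1-yl]furan-2(5H)-one | BrCC1=C[C@@H](/C=C(/CO[Si](C)(C)C(C)(C)C)C#C[Si](C)(C)C)OC1=O | intermediate
15 | ethyl (2S,3R)-3-[(4R)-2,2-dimethyl-1,3-dioxolan-4-yl]-2,3-dihydroxy-2-methylpropanoate | CCOC(=O)[C@@](C)(O)[C@H](O)[C@H]1COC(C)(C)O1 | starting material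
16 | S-ethyl (2S,3R)-3-[(4R)-2,2-dimethyl-1,3-dioxolan-4-yl]-2,3-dihydroxy-2-methylpropanethioate | CCSC(=O)[C@@](C)(O)[C@H](O)[C@H]1COC(C)(C)O1 | intermediate
17 | 3-methylbut-2-enoyl chloride | CC(C)=CC(=O)Cl | starting material
18 | S-ethyl (2S,3R)-3-[(4R)-2,2-dimethyl-1,3-dioxolan-4-yl]-2-hydroxy-2-methyl-3-[(3-methylbut-2-enoyl)oxy]propanethioate | CCSC(=O)[C@@](C)(O)[C@H](OC(=O)C=C(C)C)[C@H]1COC(C)(C)O1 | intermediate
19 | S-ethyl (2S,3R,4R)-2,4,5-trihydroxy-2-methyl-3-[(3-methylbut-2-enoyl)oxy]pentanethioate | CCSC(=O)[C@@](C)(O)[C@H](OC(=O)C=C(C)C)[C@H](O)CO | intermediate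
20 | S-ethyl (2S,3S)-2-hydroxy-2-methyl-3-[(3-methylbut-2-enoyl)oxy]-4-oxobutanethioate | CCSC(=O)[C@@](C)(O)[C@H](OC(=O)C=C(C)C)C=O | intermediate
21 | allylzinc bromide from 14 | Br[Zn]CC1=C[C@@H](/C=C(/CO[Si](C)(C)C(C)(C)C)C#C[Si](C)(C)C)OC1=O | intermediate
22 | S-ethyl (2S,3R,4R)-4-[(2R,3R)-2-{(1E)-2-[(tert-butyldimethylsilyloxy)methyl]-4-(trimethylsilyl)but-1-en-3-yn-1-yl}-4-methylidene-5-oxooxolan-3-yl]-2,4-dihydroxy-2-methyl-3-[(3-methylbut-2-enoyl)oxy]butanethioate (germacrane locants 6R,7R,8R,9R,10S) | O[C@H]([C@H]1C(=C)C(=O)O[C@@H]1/C=C(/CO[Si](C)(C)C(C)(C)C)C#C[Si](C)(C)C)[C@@H](OC(=O)C=C(C)C)[C@](C)(O)C(=O)SCC | intermediate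
23 | methacrylic acid | C=C(C)C(=O)O | starting material
24 | S-ethyl (2S,3R,4S)-4-[(2R,3S)-2-{(1E)-2-[(tert-butyldimethylsilyloxy)methyl]-4-(trimethylsilyl)but-1-en-3-yn-1-yl}-4-methylidene-5-oxooxolan-3-yl]-2-hydroxy-2-methyl-3-[(3-methylbut-2-enoyl)oxy]-4-[(2-methylprop-2-enoyl)oxy]butanethioate (6R,7S,8S,9R,10S) | C=C(C)C(=O)O[C@@H]([C@H]1C(=C)C(=O)O[C@@H]1/C=C(/CO[Si](C)(C)C(C)(C)C)C#C[Si](C)(C)C)[C@@H](OC(=O)C=C(C)C)[C@](C)(O)C(=O)SCC | intermediate
25 | S-ethyl (2S,3R,4S)-4-[(2R,3S)-2-{(1E)-2-[(tert-butyldimethylsilyloxy)methyl]but-1-en-3-yn-1-yl}-4-methylidene-5-oxooxolan-3-yl]-2-hydroxy-2-methyl-3-[(3-methylbut-2-enoyl)oxy]-4-[(2-methylprop-2-enoyl)oxy]butanethioate (6R,7S,8S,9R,10S) | C=C(C)C(=O)O[C@@H]([C@H]1C(=C)C(=O)O[C@@H]1/C=C(/CO[Si](C)(C)C(C)(C)C)C#C)[C@@H](OC(=O)C=C(C)C)[C@](C)(O)C(=O)SCC | intermediate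
26 | (6R,7S,8S,9R,10S)-15-[(tert-butyldimethylsilyl)oxy]-10-hydroxy-8-(methacryloyloxy)-9-[(3-methylbut-2-enoyl)oxy]-1-oxogermacra-4,11(13)-dien-2-yn-12,6-olide (C6 and the alkyne cis across C4=C5) | C=C(C)C(=O)O[C@H]1[C@H]2C(=C)C(=O)O[C@@H]2/C=C(/CO[Si](C)(C)C(C)(C)C)C#CC(=O)[C@@](C)(O)[C@@H]1OC(=O)C=C(C)C | intermediate
27 | (4Z,6R,7S,8S,9R,10S)-15-[(tert-butyldimethylsilyl)oxy]-8-(methacryloyloxy)-9-[(3-methylbut-2-enoyl)oxy]-1-oxo-3,10-epoxygermacra-2,4,11(13)-trien-12,6-olide | C=C(C)C(=O)O[C@H]1[C@H]2C(=C)C(=O)O[C@@H]2/C=C(/CO[Si](C)(C)C(C)(C)C)C2=CC(=O)[C@@](C)(O2)[C@@H]1OC(=O)C=C(C)C | intermediate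
28 | (4Z,6R,7S,8S,9R,10S)-15-hydroxy-8-(methacryloyloxy)-9-[(3-methylbut-2-enoyl)oxy]-1-oxo-3,10-epoxygermacra-2,4,11(13)-trien-12,6-olide | C=C(C)C(=O)O[C@H]1[C@H]2C(=C)C(=O)O[C@@H]2/C=C(/CO)C2=CC(=O)[C@@](C)(O2)[C@@H]1OC(=O)C=C(C)C | target

**Step count**
Total: 16 steps. Longest linear sequence: 13 steps (steps 1–8 and 12–16); the aldehyde branch (steps 9–11) is three steps.

**Steps most likely to fail**

Step 15 (proposed new method). Oligomerization or oxidative alkyne homocoupling may outrun closure of the strained ten-membered enynone, and the α-hydroxy acylpalladium may lose CO before it is alkynylated. The fallback uses known reactions, sets out from 24 and returns at 27. Fukuyama reduction of the thiol ester of 24 (Et3SiH, Pd/C, acetone) should give the α-hydroxy aldehyde F1. Iododesilylation (N-iodosuccinimide, AgF, MeCN) should give the iodoalkyne F2. An intramolecular Nozaki–Hiyama–Kishi reaction (CrCl2, catalytic NiCl2, THF, high dilution), a known way to close ten-membered ene-yne carbocycles, should give the macrocyclic propargylic diol F3 as C1 epimers. MnO2 would then oxidize the propargylic carbinol to hydroxy-ynone 26, isolated in this variant, and Ph3PAuNTf2 would cyclize it to 27.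

Step 13. Participation of the neighbouring C9 ester (acyloxonium formation, leading to retention or acyl scrambling), elimination towards the conjugated diene, or slow activation of the hindered carbinol may spoil the inversion. The fallback sets out from 22 and returns at 24. Dess–Martin oxidation should give the C8 ketone F4. Luche reduction (NaBH4, CeCl3·7H2O, MeOH, −78 °C) under Felkin–Anh control (hydride anti to the C9 acyloxy group) should give the 8S alcohol F5. Acylation with methacrylic anhydride and DMAP would then give 24 with no substitution at carbon.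

Step 12. Diastereoselectivity may erode if the free C10 hydroxyl chelates zinc and overrides Felkin–Anh control; attack may occur through the CH2 terminus; and the new C8 hydroxyl may lactonize onto the thiol ester or take over the senecioyl group in the aqueous medium. The fallback sets out from 14 and returns at 22. Palladium-catalysed borylation of the allylic bromide (B2pin2, Pd2(dba)3, toluene) should give the allylboronate F6. Its allylboration of 20 (toluene, 40 °C, catalytic Sc(OTf)3) runs under anhydrous, non-basic conditions through a strictly closed chair transition state and keeps C8–O masked as a borate until a cold aqueous work-up releases 22.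

**Further compounds**
F1 | step 15 | α-hydroxy aldehyde from 24 (C1 = CHO; otherwise as 24) | C=C(C)C(=O)O[C@@H]([C@H]1C(=C)C(=O)O[C@@H]1/C=C(/CO[Si](C)(C)C(C)(C)C)C#C[Si](C)(C)C)[C@@H](OC(=O)C=C(C)C)[C@](C)(O)C=O
F2 | step 15 | iodoalkyne aldehyde (C2–I; otherwise as F1) | C=C(C)C(=O)O[C@@H]([C@H]1C(=C)C(=O)O[C@@H]1/C=C(/CO[Si](C)(C)C(C)(C)C)C#CI)[C@@H](OC(=O)C=C(C)C)[C@](C)(O)C=O
F3 | step 15 | macrocyclic propargylic 1,10-diol (C1 epimers; otherwise as 26) | C=C(C)C(=O)O[C@H]1[C@H]2C(=C)C(=O)O[C@@H]2/C=C(/CO[Si](C)(C)C(C)(C)C)C#CC(O)[C@@](C)(O)[C@@H]1OC(=O)C=C(C)C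
F4 | step 13 | C8 ketone from 22 | O=C([C@H]1C(=C)C(=O)O[C@@H]1/C=C(/CO[Si](C)(C)C(C)(C)C)C#C[Si](C)(C)C)[C@@H](OC(=O)C=C(C)C)[C@](C)(O)C(=O)SCC
F5 | step 13 | 8S alcohol (C8 epimer of 22) | O[C@@H]([C@H]1C(=C)C(=O)O[C@@H]1/C=C(/CO[Si](C)(C)C(C)(C)C)C#C[Si](C)(C)C)[C@@H](OC(=O)C=C(C)C)[C@](C)(O)C(=O)SCC
F6 | step 12 | pinacol allylboronate from 14 | CC1(C)OB(CC2=C[C@@H](/C=C(/CO[Si](C)(C)C(C)(C)C)C#C[Si](C)(C)C)OC2=O)OC1(C)C
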